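## Analysis of the target

Target 10 is an achiral, mirror-symmetric trimer of acylphloroglucinols: three benzene rings joined by two methylene bridges, with no stereocentre and no ring other than the three arenes. The central ring A carries a butanoyl group on C1, free hydroxyls on C2, C4 and C6, and the two bridging CH2 groups on C3 and C5. Each of the two identical outer rings B carries the bridge on C1', hydroxyls on C2' and C4', a butanoyl group on C3', a methyl group on C5' and a methoxy group on C6'. All eighteen ring carbons are substituted, so no aromatic C–H is left for late correction. The sensitive features are the seven free phenols (air oxidation in base), the three aryl ketones and the two diarylmethane bridges, which in methylene-bridged phloroglucinols can cleave and exchange partners under base or acid when a free ortho or para hydroxyl allows a quinone methide to form. The real difficulty is the differentiation of nine phenolic oxygens, of which only two are methylated. The handle is that on ring B the methylated oxygen O6' is the only one para to the C3' butanoyl carbonyl, whereas O2' and O4' are both ortho to it and tied to its hydrogen-bonded chelate. With the three oxygens of ring A masked, O6' becomes the most acidic unchelated hydroxyl of each outer ring, and the mirror symmetry lets both rings be treated in one operation.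

## Retrosynthetic reasoning

**10 to 9.** The three O–H bonds of ring A are replaced in thought by O–benzyl bonds. Ring A must be masked because its own O4 is para to the C1 butanoyl group and would be methylated as readily as O6'. Benzyl ethers are chosen because they fall under neutral catalytic hydrogenolysis, conditions under which the bridges, the aryl ketones and the two methyl ethers of 10 are all at rest. The forward step has to remove three hindered benzyl groups from 9 without touching a carbonyl.

**9 to 7 and 8.** The two O6'–CH3 bonds are cut next, one on each ring B. They are cut late and together because 7 then contains only symmetric, unmethylated outer rings, so no unsymmetrically protected building block is needed. In 7 the only free hydroxyls are the six on the outer rings, and among them O6' is singled out by its para relationship to the C3' carbonyl. The forward reaction must deliver exactly one methyl group from 8 to each ring B, at O6' and not at O2' or O4'.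

**7 to 3 and 6.** The two bonds between the bridging CH2 carbons and C1' are cut. This leaves both CH2 groups on ring A as benzylic electrophiles in 3 and frees the one unsubstituted carbon of 6 as the nucleophile. This polarity is preferred to the reverse for two reasons. A fully etherified ring A stabilises a benzylic cation through two ortho and one para oxygen, yet it can neither act as a carbon nucleophile nor form a quinone methide, so self-condensation is excluded. And 6 has a single free carbon, so it can react only there. Two identical bonds are made in one operation.

**3 to 2, and 2 to 1.** The two C–CH2Cl bonds on C3 and C5 of ring A are cut to reveal 2, whose two free ring positions are equivalent and strongly activated. A double one-carbon electrophilic substitution has to place a chloromethyl group on each. Cutting the three benzyl ethers of 2 leads to the stock ketone 1. The ketone is benzylated, and a benzylated ring is not acylated, because a Lewis acid would strip benzyl ethers ortho to the newly formed carbonyl.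

**6 to 4 and 5.** The aryl–carbonyl bond of 6 is cut to the symmetric triol 4 and the acid chloride 5. The two unsubstituted carbons of 4 are equivalent, so the Friedel–Crafts acylation can give only one ketone.

## Alternatives that were turned down

**Alternative 1:** Each outer ring would be cut across C1'–C2' and C5'–C6'. This leads back to the bis(ynol ether) 1,3,5-tris(benzyloxy)-2,4-bis(3-methoxyprop-2-yn-1-yl)benzene A2 and two molecules of 3-ethoxy-4-methylcyclobut-2-en-1-one A3.
- Forward key step: heating opens A3 to a vinylketene, which adds to each alkyne by [2+2] cycloaddition. Four-electron ring opening and six-electron electrocyclisation then close both rings B and give the bis(resorcinol ether) A1 (Danheiser benzannulation).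
- For it: the methoxy group on C6' and the bridge on C1' are placed by the atoms of the alkyne, not by a choice among hydroxyls. On that single point it is stronger than the chosen route.
- Against it: A1 carries none of the three butanoyl groups. Ring A (C1) and both rings B (C3') would have to be acylated late, under Friedel–Crafts conditions that endanger the benzyl ethers. O4' arrives as an ethyl ether that must be cleaved beside the O6' methyl ether, which again leans on the ortho relationship to the new ketone. A2 is a doubly propargylic bis(ynol ether), sensitive to acid and heat, and both A2 and A3 need several steps of their own.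
- Comparison: the sequence rebuilds a substitution pattern that 4 supplies directly. The chosen strategy gives up the built-in placement of the methyl ether but reaches the same differentiation in one step, on a precursor made from two stock phenols.

**Alternative 2:** Ring A would be cut at C2–C3, C4–C5 and C6–C1 into two molecules of the benzyl ynol ether 2-[3-(benzyloxy)prop-2-yn-1-yl]-1,3,5-trimethoxy-4-methylbenzene A5 and one of the ynone 1-(benzyloxy)hex-1-yn-3-one A6.
- Forward key step: a [2+2+2] cyclotrimerisation under a cationic monovalent rhodium catalyst ([Rh(cod)2]BF4, BINAP), which has to join the three alkynes head to tail to give A4.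
- For it: the hexasubstituted ring A appears in one step with all six substituents in place, with no electrophilic substitution on a crowded ring and no labile benzylic halide. In convergence it beats the chosen route.
- Against it: the key step needs a 2:1 cross-selection between two alkynes of different electronic character and complete head-to-tail orientation. Homotrimerisation of A5 is the obvious competitor, and benzyl alkynyl ethers rearrange to ketenes on mild warming. A4 still lacks the two outer butanoyl groups and has all three outer oxygens as methyl ethers, so two acylations and a chelation-guided cleavage of four ortho methyl ethers would follow.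
- Comparison: that ortho-selective cleavage is a well-behaved way to tell O6' from O2' and O4', and is arguably at least as dependable as selective methylation. The chosen strategy offers instead a carbon skeleton assembled by classical, predictable steps, so that only the methylation is open to doubt.

**Alternative 3:** The same two CH2–C1' bonds are cut as in the chosen route, but with the polarity of ring A inverted. The bis(chloride) 3 would be turned into the bis(benzylzinc chloride) A8 and coupled with two molecules of the aryl bromide 1-(3-bromo-2,4,6-trimethoxy-5-methylphenyl)butan-1-one A9.
- Forward key step: zinc insertion (Zn, LiCl) into both C–Cl bonds, then Negishi coupling under Pd(OAc)2 and SPhos, through zerovalent palladium, to give the permethylated trimer A7.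
- For it: the site of C–C bond formation is fixed by the position of bromine, free phenols and acid are kept away from the bridge-forming step, and benzylzinc reagents tolerate ketones. As a bond construction it is at least the equal of a Friedel–Crafts alkylation.
- Against it: each new bond joins two carbons that are both flanked by two ortho substituents. The very ionisable chloride 3 invites Wurtz-type homocoupling during zinc insertion. A9 costs a permethylation and a bromination of 6. Afterwards A7 has six outer methyl ethers, four of which (O2' and O4' of each ring) must be removed while O6' is kept, together with three benzyl groups, under strong Lewis acid that a methylene-bridged polyphenol tolerates poorly. The second ortho ether on a ketone already chelated to boron is slow to go.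
- Comparison: the oxygen differentiation is the mirror image of the chosen one, bought with more steps. The chosen strategy makes the same bonds without metal and never installs a methyl group that has to be taken off again.

Key step: step 5

Assumption: 1-(2,4,6-trihydroxyphenyl)butan-1-one (1) is taken to be a stock chemical. The target has no stereocentre, so no configuration has to be set.

## Route

Step 1
Reactants: 1 1-(2,4,6-trihydroxyphenyl)butan-1-one
Product: 2 1-[2,4,6-tris(benzyloxy)phenyl]butan-1-one
Conditions: BnBr (3.6 equiv), K2CO3 (4.5 equiv), DMF, 70 °C
Reagents that add atoms: benzyl bromide, BrCc1ccccc1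
Why: Williamson ether synthesis on the three phenoxides; the butanoyl group lowers the nucleophilicity of the ring carbons, so O-benzylation should dominate over C-benzylation, and heating with excess benzyl bromide carries the slow, chelated ortho hydroxyl to the ether.

Step 2
Reactants: 2 1-[2,4,6-tris(benzyloxy)phenyl]butan-1-one
Product: 3 1-[2,4,6-tris(benzyloxy)-3,5-bis(chloromethyl)phenyl]butan-1-one
Conditions: ClCH2OCH3 (6 equiv), ZnCl2 (0.2 equiv), CH2Cl2, 0 °C to 20 °C; used crude without chromatography
Reagents that add atoms: chloromethyl methyl ether, COCCl
Why: Blanc-type chloromethylation (electrophilic aromatic substitution by the methoxymethyl cation, then exchange of methoxide for chloride); C3 and C5 are each ortho to two and para to one benzyloxy group, the ketone is twisted out of conjugation by its two ortho ethers, and the flanking benzyloxy groups should shield the product from diarylmethane formation, as in the exhaustive halomethylation of 1,3,5-trialkoxybenzenes.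

Step 3
Reactants: 4 2-methylbenzene-1,3,5-triol (2,4,6-trihydroxytoluene); 5 butanoyl chloride
Product: 6 1-(2,4,6-trihydroxy-3-methylphenyl)butan-1-one
Conditions: AlCl3 (4 equiv), PhNO2, 25 to 60 °C; then ice, aq. HCl
Reagents that add atoms: butanoyl chloride (5), CCCC(Cl)=O
Why: Friedel–Crafts acylation; the two unsubstituted carbons of 4 are equivalent by symmetry, so only one ketone can form, its chelated and electron-poorer ring resists a second acylation, and any aryl ester formed on oxygen is carried to the ketone by Fries rearrangement under the same conditions.

Step 4
Reactants: 3 1-[2,4,6-tris(benzyloxy)-3,5-bis(chloromethyl)phenyl]butan-1-one; 6 1-(2,4,6-trihydroxy-3-methylphenyl)butan-1-one (3 equiv)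
Product: 7 1-{2,4,6-tris(benzyloxy)-3,5-bis[(3-butanoyl-2,4,6-trihydroxy-5-methylphenyl)methyl]phenyl}butan-1-one
Conditions: ZnCl2 (0.5 equiv), 1,4-dioxane, N2, 20 to 40 °C
Reagents that add atoms: none
Why: Two-fold Friedel–Crafts benzylation by an SN1 path: ZnCl2 ionises each C–Cl bond of 3 to a benzylic cation stabilised by two ortho and one para benzyloxy oxygen, which is captured by the only unsubstituted ring carbon (C5) of 6, activated by two ortho and one para hydroxyl. O-Benzylation of 6 is reversible under these conditions and drains to the C-alkylated product, and 3, having neither a free ring position nor a free hydroxyl, cannot condense with itself.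

Step 5
Reactants: 7 1-{2,4,6-tris(benzyloxy)-3,5-bis[(3-butanoyl-2,4,6-trihydroxy-5-methylphenyl)methyl]phenyl}butan-1-one; 8 dimethyl sulfate (2.1 equiv)
Product: 9 1-{2,4,6-tris(benzyloxy)-3,5-bis[(3-butanoyl-2,4-dihydroxy-6-methoxy-5-methylphenyl)methyl]phenyl}butan-1-one
Conditions: Me2SO4 (2.1 equiv, slow addition), K2CO3 (2.2 equiv), acetone, N2, 20 to 45 °C
Reagents that add atoms: dimethyl sulfate (8), COS(=O)(=O)OC
Why: K2CO3 removes the most acidic proton of each ring B, that of O6'–H, which is para to the C3' carbonyl and outside its chelate, and the resulting vinylogous carboxylate attacks a methyl group of 8 at oxygen in an SN2 step with loss of methyl sulfate. The closest known reaction type is the partial methylation of 2,4,6-trihydroxyaryl ketones and their C-methyl homologues with dimethyl sulfate and a carbonate base in acetone, which goes to the 4-O-methyl ether. No ring is closed and no stereocentre is formed. The site selectivity needed, O6' over O2' and O4', rests on the substrate: both competing hydroxyls are ortho to the butanoyl group, one held in the six-membered hydrogen-bonded chelate and the other wedged beside the acyl chain, and once O6' is ionised the more electron-rich carbonyl should bind them more tightly still. The degree of methylation is held at one methyl per ring by charging just over two equivalents of 8 slowly, the monomethyl ether being a weaker acid than its precursor. O- over C-methylation is favoured by the hard electrophile and the potassium phenoxide in acetone, and every carbon of ring B is already substituted, so C-attack would cost aromaticity. Ring A cannot interfere because its three oxygens are benzyl ethers, and the two outer rings, insulated from each other by sp3 carbons, should react independently and alike. The two ortho substituents of O6' (the C5' methyl group and the C1' bridge) are expected to slow, not divert, the transfer of so small a group.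

Step 6
Reactants: 9 1-{2,4,6-tris(benzyloxy)-3,5-bis[(3-butanoyl-2,4-dihydroxy-6-methoxy-5-methylphenyl)methyl]phenyl}butan-1-one
Product: 10 1-{3,5-bis[(3-butanoyl-2,4-dihydroxy-6-methoxy-5-methylphenyl)methyl]-2,4,6-trihydroxyphenyl}butan-1-one
Conditions: H2 (1 atm), 10% Pd/C, EtOAc–MeOH, 20 °C
Reagents that add atoms: none
Why: Catalytic hydrogenolysis of the three benzyl aryl ethers under neutral conditions; methyl ethers and diarylmethane C–C bonds are inert, the butanoyl carbonyls flanked by ortho oxygens should survive at atmospheric pressure in a neutral solvent, and no acid or base is present that could set the methylene bridges in motion.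

## Compound list

1 | 1-(2,4,6-trihydroxyphenyl)butan-1-one | CCCC(=O)c1c(O)cc(O)cc1O | starting material
2 | 1-[2,4,6-tris(benzyloxy)phenyl]butan-1-one | CCCC(=O)c1c(OCc2ccccc2)cc(OCc2ccccc2)cc1OCc1ccccc1 | intermediate
3 | 1-[2,4,6-tris(benzyloxy)-3,5-bis(chloromethyl)phenyl]butan-1-one | CCCC(=O)c1c(OCc2ccccc2)c(CCl)c(OCc2ccccc2)c(CCl)c1OCc1ccccc1 | intermediate
4 | 2-methylbenzene-1,3,5-triol (2,4,6-trihydroxytoluene) | Cc1c(O)cc(O)cc1O | starting material
5 | butanoyl chloride | CCCC(Cl)=O | starting material
6 | 1-(2,4,6-trihydroxy-3-methylphenyl)butan-1-one | CCCC(=O)c1c(O)cc(O)c(C)c1O | intermediate
7 | 1-{2,4,6-tris(benzyloxy)-3,5-bis[(3-butanoyl-2,4,6-trihydroxy-5-methylphenyl)methyl]phenyl}butan-1-one | CCCC(=O)c1c(OCc2ccccc2)c(Cc2c(O)c(C(=O)CCC)c(O)c(C)c2O)c(OCc2ccccc2)c(Cc2c(O)c(C(=O)CCC)c(O)c(C)c2O)c1OCc1ccccc1 | intermediate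
8 | dimethyl sulfate | COS(=O)(=O)OC | starting material
9 | 1-{2,4,6-tris(benzyloxy)-3,5-bis[(3-butanoyl-2,4-dihydroxy-6-methoxy-5-methylphenyl)methyl]phenyl}butan-1-one | CCCC(=O)c1c(OCc2ccccc2)c(Cc2c(O)c(C(=O)CCC)c(O)c(C)c2OC)c(OCc2ccccc2)c(Cc2c(O)c(C(=O)CCC)c(O)c(C)c2OC)c1OCc1ccccc1 | intermediate
10 | 1-{3,5-bis[(3-butanoyl-2,4-dihydroxy-6-methoxy-5-methylphenyl)methyl]-2,4,6-trihydroxyphenyl}butan-1-one | CCCC(=O)c1c(O)c(Cc2c(O)c(C(=O)CCC)c(O)c(C)c2OC)c(O)c(Cc2c(O)c(C(=O)CCC)c(O)c(C)c2OC)c1O | target

## Step count and risk

Total step count: 6. Longest linear sequence: 5 steps (steps 1, 2, 4, 5 and 6; step 3 is the one-step branch to 6).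

**Step 5 (key step).** The most likely failure is loss of site control: methyl transfer to O2' or O4' beside or after O6', or stalling at the doubly flanked O6'. Because both rings must come out right, any leak is multiplied, and the isomeric ethers of a large polyphenol would be hard to separate.
- Fallback: the methylation is moved to the monomer, setting out from 6. With one equivalent of 8 and K2CO3 in acetone, 6 is methylated at its para hydroxyl, which there has only one ortho substituent, to give 1-(2,6-dihydroxy-4-methoxy-3-methylphenyl)butan-1-one F1. Any isomer is removed at this small-molecule stage.
- The free ring carbon of F1, flanked by hydroxyl and methoxy, is then benzylated twice by 3 under the conditions of step 4.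
- The fallback comes back to the route at 9.

**Step 2.** The benzylic cation of the product may alkylate unreacted 2 or a benzyl ether ring (diarylmethane formation). The acid may strip a benzyl group ortho to the ketone, the reaction may stall after the first chloromethylation, and the product may hydrolyse on work-up.
- Fallback: the two carbons are brought in at the aldehyde level, setting out from 1. Rieche formylation (Cl2CHOCH3, TiCl4, CH2Cl2) on the free triol gives 5-butanoyl-2,4,6-trihydroxybenzene-1,3-dicarbaldehyde F2.
- Benzylation (benzyl bromide, K2CO3, DMF) gives 2,4,6-tris(benzyloxy)-5-butanoylbenzene-1,3-dicarbaldehyde F3.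
- NaBH4 at low temperature reduces the two aldehydes ahead of the hindered ketone to 1-[2,4,6-tris(benzyloxy)-3,5-bis(hydroxymethyl)phenyl]butan-1-one F4.
- The stable diol F4 is condensed with 6 under catalytic p-toluenesulfonic acid in dioxane, with water as the only by-product.
- The fallback comes back to the route at 7.

**Step 4.** The acid released may drive exchange of the benzylic unit between rings (retro-Friedel–Crafts and transfer of the bridge), the second alkylation may lag behind the first, or a benzyl ether may be lost to ZnCl2 and HCl.
- Fallback: the same bond is made by anionic C-benzylation, setting out from 3 and 6. The sodium phenoxide of 6 (NaOMe, then THF–toluene, 0 °C) is alkylated at carbon by 3, as in the base-mediated C-alkylation of acylphloroglucinols by allylic and benzylic halides.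
- The medium stays basic, and ring A, lacking a free hydroxyl, cannot open a quinone methide path to bridge cleavage.
- The fallback makes no new compound (F0) and comes back to the route at 7.

**Step 6.** The butanoyl carbonyls may be over-reduced, or the reaction may stall at partly benzylated stages because each benzyl ether is flanked by two substituents. The freed heptaphenol may also oxidise in air during work-up.
- Fallback: Lewis-acid debenzylation, setting out from 9, with BCl3 and pentamethylbenzene in CH2Cl2 at −78 °C. The benzyl cations are trapped by the arene.
- The O6' methyl ethers, not being ortho to a carbonyl, are not activated by chelation and should stay.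
- The fallback makes no new compound (F0) and comes back to the route at 10.

## Further compounds

F1 | step 5 | 1-(2,6-dihydroxy-4-methoxy-3-methylphenyl)butan-1-one | CCCC(=O)c1c(O)cc(OC)c(C)c1O
F2 | step 2 | 5-butanoyl-2,4,6-trihydroxybenzene-1,3-dicarbaldehyde | CCCC(=O)c1c(O)c(C=O)c(O)c(C=O)c1O
F3 | step 2 | 2,4,6-tris(benzyloxy)-5-butanoylbenzene-1,3-dicarbaldehyde | CCCC(=O)c1c(OCc2ccccc2)c(C=O)c(OCc2ccccc2)c(C=O)c1OCc1ccccc1
F4 | step 2 | 1-[2,4,6-tris(benzyloxy)-3,5-bis(hydroxymethyl)phenyl]butan-1-one | CCCC(=O)c1c(OCc2ccccc2)c(CO)c(OCc2ccccc2)c(CO)c1OCc1ccccc1
F0 | step 4 | none | none
F0 | step 6 | none | none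
A1 | alternative 1 | 1,3,5-tris(benzyloxy)-2,4-bis[(4-ethoxy-2-hydroxy-6-methoxy-5-methylphenyl)methyl]benzene | CCOc1cc(O)c(Cc2c(OCc3ccccc3)cc(OCc3ccccc3)c(Cc3c(O)cc(OCC)c(C)c3OC)c2OCc2ccccc2)c(OC)c1C
A2 | alternative 1 | 1,3,5-tris(benzyloxy)-2,4-bis(3-methoxyprop-2-yn-1-yl)benzene | COC#CCc1c(OCc2ccccc2)cc(OCc2ccccc2)c(CC#COC)c1OCc1ccccc1
A3 | alternative 1 | 3-ethoxy-4-methylcyclobut-2-en-1-one | CCOC1=CC(=O)C1C
A4 | alternative 2 | 1-{2,4,6-tris(benzyloxy)-3,5-bis[(2,4,6-trimethoxy-3-methylphenyl)methyl]phenyl}butan-1-one | CCCC(=O)c1c(OCc2ccccc2)c(Cc2c(OC)cc(OC)c(C)c2OC)c(OCc2ccccc2)c(Cc2c(OC)cc(OC)c(C)c2OC)c1OCc1ccccc1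
A5 | alternative 2 | 2-[3-(benzyloxy)prop-2-yn-1-yl]-1,3,5-trimethoxy-4-methylbenzene | COc1cc(OC)c(C)c(OC)c1CC#COCc1ccccc1
A6 | alternative 2 | 1-(benzyloxy)hex-1-yn-3-one | CCCC(=O)C#COCc1ccccc1
A7 | alternative 3 | 1-{2,4,6-tris(benzyloxy)-3,5-bis[(3-butanoyl-2,4,6-trimethoxy-5-methylphenyl)methyl]phenyl}butan-1-one | CCCC(=O)c1c(OCc2ccccc2)c(Cc2c(OC)c(C(=O)CCC)c(OC)c(C)c2OC)c(OCc2ccccc2)c(Cc2c(OC)c(C(=O)CCC)c(OC)c(C)c2OC)c1OCc1ccccc1
A8 | alternative 3 | {[2,4,6-tris(benzyloxy)-5-butanoylbenzene-1,3-diyl]bis(methylene)}bis(chloridozinc) | CCCC(=O)c1c(OCc2ccccc2)c(C[Zn]Cl)c(OCc2ccccc2)c(C[Zn]Cl)c1OCc1ccccc1
A9 | alternative 3 | 1-(3-bromo-2,4,6-trimethoxy-5-methylphenyl)butan-1-one | CCCC(=O)c1c(OC)c(Br)c(OC)c(C)c1OC
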